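Catalyst intermediate A goes forward to catalyst intermediate B much faster than it dies to spent catalyst, 43 s⁻¹ against 0.23 s⁻¹, and the set-ups below are judged on that comparison.

    reagent + free catalyst ⇌ catalyst intermediate A (K1 = 89 M⁻¹, k1 = 8800 M⁻¹ s⁻¹)
    catalyst intermediate A → catalyst intermediate B (k2 = 43 s⁻¹)
    starting material + catalyst intermediate B → catalyst intermediate C (k3 = 1.9 × 10⁵ M⁻¹ s⁻¹)
    catalyst intermediate C → free catalyst + target (k4 = 3100 s⁻¹)
    catalyst intermediate A → spent catalyst (k5 = 0.23 s⁻¹)
    starting material + protic impurity → quenched substrate (k6 = 63 M⁻¹ s⁻¹)

| flask | starting material | reagent | protic impurity | free catalyst | remark | time |
|---|---|---|---|---|---|---|
| blue | 10 mM | 1.00 equiv | 5.00 mM | 0.1 mol% | a single well-mixed tank run continuously and read at steady state, 10 min in it on average |  |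
| ochre | 10 mM | 1.00 equiv | 5.00 mM | 0.1 mol% | everything together in a closed stirred flask, run for 10 min | 10 min |
| violet | 10 mM | 1.00 equiv (fed, over 8.00 min) | 5.00 mM | 0.1 mol% | a stirred flask in which reagent is dosed at a steady rate over 8.00 min without added volume, worked up at 10 min | 10 min |
| amber | 10 mM (fed, over 8.00 min) | 1.00 equiv | 5.00 mM | 0.1 mol% | a stirred flask in which starting material is dosed at a steady rate over 8.00 min without added volume, worked up at 10 min | 10 min |

* the set-up with the highest amount of target at the outlet or at the end, in percent of the starting material put in ("none" if the first two lie within 2 percentage points) (blue / ochre / violet / amber / none)
* amount of target at the outlet or at the end, in percent of the starting material put in, blue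
* amount of target at the outlet or at the end, in percent of the starting material put in, ochre
* amount of target at the outlet or at the end, in percent of the starting material put in, violet
* amount of target at the outlet or at the end, in percent of the starting material put in, amber

Minutes of the meeting. I opened with the round of the catalyst: free catalyst binds reagent to give catalyst intermediate A, which turns into catalyst intermediate B; that takes up starting material to give catalyst intermediate C, which releases target and free catalyst. I proposed to carry one number, the turnover budget (the usual term is turnover number), the forward constant of catalyst intermediate A divided by its death constant, 187, which is the average count of rounds before a catalyst dies. Multiplied by the loading of 0.1 mol%, it caps target at 18.7% of the starting material.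

A colleague objected that catalyst intermediate A also falls back to reagent and free catalyst, and that dosing changes every concentration. I answered that what falls back must pass the same fork again, and that both exits of the fork act on [catalyst intermediate A], so their ratio contains no concentration, and dosing shifts when turnovers happen, not how many.

Another colleague feared the protic impurity. I replied that its 5.00 mM against 10 mM of starting material leaves 50.0%, more than the cap asks for, and that catalyst intermediate B has no exit but starting material.

Last came the question of time. Taking the binding in ochre as at equilibrium, with the equilibrium constant times [reagent] at 0.89, catalyst intermediate A holds about half of the working catalyst, so the catalyst's half-life there is near 0.107 min, far shorter than 10 min, and ochre reaches 18.7%, by my reckoning. That half-life rests on ochre's charged reagent and does not carry to violet and amber, where one species arrives by feed; but each feed, at its steady rate, brings the cap's worth of its species in 1.50 min, less than its 8.00 min, so I put violet and amber at 18.7% as well. In blue, catalyst stays 10 min on average, and the share dying before it leaves gives 18.4%. The gap of 0.30 percentage points stands against a margin of 2 points, so I committed to none.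

The forecast gave 18.3%, 18.7%, 18.7% and 18.6% for blue, ochre, violet and amber, and none as best, holding that “the yield is capped near 18.7% however the reagent or starting material is fed”; for blue and amber I had 18.4% and 18.7%.

The simulation gives 18.3%, 18.7%, 18.7% and 18.7% in that order, and none as best.

Ochre's target divided by its loading reads 187 turnovers, beside the budget of 187, with spent catalyst at 100% of the catalyst charged at 10.0 min. The neighbouring flask is ochre with 0.06 mol% of free catalyst, its other charges and its time held, and the same budget times that loading gives 11.2%. Simulated, that neighbour ends with 11.2% of target, spent catalyst at 100% of the catalyst charged, and 39% of its starting material still there at 10.0 min.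

The rate constants are assumed; no experiment stands behind them.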